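**Retrosynthetic overview**
1. Feature: the central 1,4-dioxane (O–C6–C7–O–C6′–C7′) is the head-to-tail dimer of an (R)-aryl(hydroxy)-C2 unit. Each C6 is therefore an anomeric O–CH carbon bonded to C5, the carbon wedged between quaternary C4 and C10, and each C7 carries the ring C arene.
2. Last disconnection, the two C9–C10 bonds: both B rings come from acid-mediated cationic cyclisation of the arenes onto tetrasubstituted C5=C10 alkenes, which sets C5 and C10.
3. Key disconnection, the two C5–C6 bonds: a 2,6,6-trimethylcyclohexenyl trifluoroborate (ring A) adds twice to the bis-oxocarbenium ion from the dioxane-3,6-diyl diacetate, which sets C6.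
4. The diacetate comes by reductive acetylation from the homochiral (R,R) dilactone that two molecules of a 3-isopropyl-4-methoxymandelic acid form head to tail, so C7 never passes through a free α-hydroxy aldehyde. The acid comes from 2-isopropylanisole by Friedel–Crafts glyoxylation and asymmetric transfer hydrogenation; the borate comes from 2,2,6-trimethylcyclohexanone by a Shapiro reaction.
5. Ring order: ring C (bought) → dioxane → preformed ring A attached → rings B and B′ closed last.

Key step: step 8

Remark: diacetate 9 is drawn as one anomer but is used as the anomeric mixture that step 5 gives, because both acetal carbons become planar in step 8; ketone 10 is used as the racemate, its stereocentre being lost in step 7.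

**Step 1**
Reactants: 1 2-isopropylanisole; 2 ethyl chlorooxoacetate
Product: 3 ethyl 2-(3-isopropyl-4-methoxyphenyl)-2-oxoacetate
Conditions: AlCl3, CH2Cl2, 0 °C
Reagents that add atoms: none
Why: Friedel–Crafts acylation; the methoxy group directs the acylium ion of 2 to its free para position, which gives the 3-isopropyl-4-methoxyphenyl pattern of ring C, and the deactivated keto ester is not acylated again.

**Step 2**
Reactants: 3 ethyl 2-(3-isopropyl-4-methoxyphenyl)-2-oxoacetate
Product: 4 ethyl (2R)-2-hydroxy-2-(3-isopropyl-4-methoxyphenyl)acetate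
Conditions: RuCl[(S,S)-TsDPEN](p-cymene) (1 mol%), HCO2H/Et3N (5:2), DMF, 25 °C
Reagents that add atoms: none
Why: Noyori–Ikariya asymmetric transfer hydrogenation of an aryl α-keto ester; the (S,S) ligand should place the aryl group next to the η6-arene and deliver hydride to the ketone face that gives the (R) alcohol (the spatial sense of (S)-1-arylethanols, with the descriptor changed by the ester priority), which sets C7.

**Step 3**
Reactants: 4 ethyl (2R)-2-hydroxy-2-(3-isopropyl-4-methoxyphenyl)acetate
Product: 5 (2R)-2-hydroxy-2-(3-isopropyl-4-methoxyphenyl)acetic acid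
Conditions: LiOH·H2O, THF/H2O, 0 °C; then 1 M HCl
Reagents that add atoms: lithium hydroxide, [Li+].[OH-]
Why: ester saponification; the α-hydroxy carboxylate is not enolised at 0 °C, so C7 stays (R), and crystallisation of the acid can raise its enantiomeric purity.

**Step 4**
Reactants: 5 (2R)-2-hydroxy-2-(3-isopropyl-4-methoxyphenyl)acetic acid (first molecule, acyl donor); 5 (2R)-2-hydroxy-2-(3-isopropyl-4-methoxyphenyl)acetic acid (second molecule, hydroxy component)
Product: 7 (3R,6R)-3,6-bis(3-isopropyl-4-methoxyphenyl)-1,4-dioxane-2,5-dione, via linear seco acid 6 (not isolated)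
Conditions: TsOH·H2O (5 mol%), toluene (0.05 M in 5), reflux, Dean–Stark
Reagents that add atoms: none
Why: acid-catalysed cyclodimerisation (double Fischer esterification) with azeotropic removal of two molecules of water: the carboxyl group of one molecule of 5 esterifies the hydroxy group of a second molecule to give linear dimer 6, whose remaining hydroxy and carboxyl groups close the six-membered dilactone; no bond to C7 is broken, so two (R) acids can only give the cis (R,R) dilactone, whose boat-shaped ring holds both aryl groups pseudoequatorial.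

**Step 5**
Reactants: 7 (3R,6R)-3,6-bis(3-isopropyl-4-methoxyphenyl)-1,4-dioxane-2,5-dione
Product: 9 (2R,3R,5R,6R)-2,5-bis(3-isopropyl-4-methoxyphenyl)-1,4-dioxane-3,6-diyl diacetate, via bis(diisobutylaluminium) lactolate 8 (not isolated)
Conditions: iBu2AlH (2.3 equiv), CH2Cl2, −78 °C; then pyridine, DMAP, Ac2O, −78 → −20 °C
Reagents that add atoms: acetic anhydride, CC(=O)OC(C)=O
Why: reductive acetylation of a lactone; each carbonyl is reduced only to the tetrahedral aluminium hemiacetal, which is acetylated in the cold before the ring can open, so the homochiral dimer is kept and no enolisable hydroxy aldehyde is formed.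

**Step 6**
Reactants: 10 2,2,6-trimethylcyclohexanone; 11 2,4,6-triisopropylbenzenesulfonohydrazide
Product: 12 N′-[(1E)-2,2,6-trimethylcyclohexylidene]-2,4,6-triisopropylbenzenesulfonohydrazide
Conditions: conc. HCl (cat.), MeCN, rt
Reagents that add atoms: none
Why: acid-catalysed hydrazone condensation; the sulfonylamino group should settle anti to the quaternary carbon and therefore syn to the only α-C–H, as the Shapiro reaction requires.

**Step 7**
Reactants: 12 N′-[(1E)-2,2,6-trimethylcyclohexylidene]-2,4,6-triisopropylbenzenesulfonohydrazide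
Product: 15 potassium trifluoro(2,6,6-trimethylcyclohex-1-en-1-yl)borate, via alkenyllithium 13 (not isolated), via lithium triisopropoxyborate 14 (not isolated)
Conditions: n-BuLi (2.2 equiv), TMEDA, THF/hexane, −78 → 0 °C; B(OiPr)3, −78 °C → rt; aq. KHF2, MeOH
Reagents that add atoms: triisopropyl borate, CC(C)OB(OC(C)C)OC(C)C; potassium hydrogen difluoride, F.[F-].[K+]
Why: Shapiro reaction; N–H and syn α-C–H deprotonation followed by loss of sulfinate and N2 gives the tetrasubstituted alkenyllithium with the double bond fixed by the single α-hydrogen, and borylation with fluoride exchange gives the stable trifluoroborate.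

**Step 8**
Reactants: 9 (2R,3R,5R,6R)-2,5-bis(3-isopropyl-4-methoxyphenyl)-1,4-dioxane-3,6-diyl diacetate; 15 potassium trifluoro(2,6,6-trimethylcyclohex-1-en-1-yl)borate
Product: 17 (2R,3R,5R,6R)-2,5-bis(3-isopropyl-4-methoxyphenyl)-3,6-bis(2,6,6-trimethylcyclohex-1-en-1-yl)-1,4-dioxane, via monoalkenylated monoacetate 16 (not isolated)
Conditions: 15 (3 equiv), BF3·OEt2 (4 equiv), MeCN/CH2Cl2, −40 → 0 °C; then aq. NaHCO3
Reagents that add atoms: none
Why: BF3·OEt2 strips fluoride from 15 (giving the alkenyldifluoroborane and KBF4) and ionises an anomeric acetate of 9 to the C6 oxocarbenium ion stabilised by the ring oxygen; the alkenyl borane attacks through its boron-bearing carbon (the future C5), the developing charge sits on the tertiary C10 β to boron, and loss of boron restores the C5=C10 alkene, after which the sequence repeats at C6′ on monoacetate 16. The closest known reaction type is the BF3-promoted C-glycosylation-type addition of potassium alkenyltrifluoroborates to cyclic oxocarbenium ions generated from anomeric acetates. No ring is closed: two C5–C6 σ bonds join three fragments at the carbon that lies between quaternary C4 and the future quaternary C10. C6 and C6′ are set by the C7 and C7′ stereocentres: the homochiral dimer holds both aryl groups on one face of the dioxane, so each half-chair oxocarbenium ion is attacked axially from the opposite face, anti to the pseudoaxial aryl group on the neighbouring carbon, which gives the 2,3-trans (6R) and C2-symmetric 2,5-cis arrangement. The step needs ipso attack at C5 in preference to protodeboronation and loss of the exocyclic acetate in preference to opening of the para-methoxybenzylic C7–O bond; the β-boron-stabilised tertiary cation, the better leaving-group ability of acetate under BF3, the low temperature and the excess of 15 should secure this, and C7 is not touched.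

**Step 9**
Reactants: 17 (2R,3R,5R,6R)-2,5-bis(3-isopropyl-4-methoxyphenyl)-3,6-bis(2,6,6-trimethylcyclohex-1-en-1-yl)-1,4-dioxane
Product: 19 CNP0327150.1 = C2-symmetric dimer of 12-methoxyabieta-8,11,13-triene joined by the oxygen bridges C6–O–C7′ and C6′–O–C7 (5S,6R,7R,10S in each half; 6α-O and 7β-O; trans A/B), via monocyclised half-closed dioxane 18 (not isolated)
Conditions: TfOH (2.5 equiv), CH2Cl2, −78 → −20 °C
Reagents that add atoms: none
Why: cationic Friedel–Crafts cycloalkylation (arene-terminated cation–olefin cyclisation); TfOH protonates each tetrasubstituted alkene at C5 (a C5 cation would sit next to the C6 oxygen) and the tertiary C10 cation is captured by C9, the arene position ortho to C7 and para to the isopropyl group (the other ortho position is blocked between C7 and the isopropyl group), through a chair-like six-membered transition state with C4, O6 and O7 equatorial on ring B and the C10 methyl axial, which gives the trans A/B fusion (5S,10S; H5 anti to H6) in both halves, reversible proton loss from the C10 cation letting C5 adjust before ring closure.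

**Compound list**
1 | 2-isopropylanisole | COc1ccccc1C(C)C | starting material
2 | ethyl chlorooxoacetate | CCOC(=O)C(=O)Cl | starting material
3 | ethyl 2-(3-isopropyl-4-methoxyphenyl)-2-oxoacetate | CCOC(=O)C(=O)c1ccc(OC)c(C(C)C)c1 | intermediate
4 | ethyl (2R)-2-hydroxy-2-(3-isopropyl-4-methoxyphenyl)acetate | CCOC(=O)[C@H](O)c1ccc(OC)c(C(C)C)c1 | intermediate
5 | (2R)-2-hydroxy-2-(3-isopropyl-4-methoxyphenyl)acetic acid | OC(=O)[C@H](O)c1ccc(OC)c(C(C)C)c1 | intermediate
6 | linear seco acid, (2R)-2-{[(2R)-2-hydroxy-2-(3-isopropyl-4-methoxyphenyl)acetyl]oxy}-2-(3-isopropyl-4-methoxyphenyl)acetic acid | OC(=O)[C@H](OC(=O)[C@H](O)c1ccc(OC)c(C(C)C)c1)c1ccc(OC)c(C(C)C)c1 | intermediate (not isolated)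
7 | (3R,6R)-3,6-bis(3-isopropyl-4-methoxyphenyl)-1,4-dioxane-2,5-dione | COc1ccc(cc1C(C)C)[C@H]1OC(=O)[C@H](OC1=O)c1ccc(OC)c(C(C)C)c1 | intermediate
8 | bis(diisobutylaluminium) lactolate of 7 (3,6-bis(diisobutylaluminiooxy)-2,5-diaryl-1,4-dioxane, acetal carbons undefined) | COc1ccc(cc1C(C)C)[C@H]1OC(O[Al](CC(C)C)CC(C)C)[C@H](OC1O[Al](CC(C)C)CC(C)C)c1ccc(OC)c(C(C)C)c1 | intermediate (not isolated)
9 | (2R,3R,5R,6R)-2,5-bis(3-isopropyl-4-methoxyphenyl)-1,4-dioxane-3,6-diyl diacetate | COc1ccc(cc1C(C)C)[C@H]1O[C@H](OC(C)=O)[C@H](O[C@@H]1OC(C)=O)c1ccc(OC)c(C(C)C)c1 | intermediate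
10 | 2,2,6-trimethylcyclohexanone (racemic) | CC1CCCC(C)(C)C1=O | starting material
11 | 2,4,6-triisopropylbenzenesulfonohydrazide | CC(C)c1cc(C(C)C)c(c(c1)C(C)C)S(=O)(=O)NN | starting material
12 | N′-[(1E)-2,2,6-trimethylcyclohexylidene]-2,4,6-triisopropylbenzenesulfonohydrazide | CC1CCCC(C)(C)/C1=N/NS(=O)(=O)c1c(C(C)C)cc(C(C)C)cc1C(C)C | intermediate
13 | (2,6,6-trimethylcyclohex-1-en-1-yl)lithium | CC1=C([Li])C(C)(C)CCC1 | intermediate (not isolated)
14 | lithium triisopropoxy(2,6,6-trimethylcyclohex-1-en-1-yl)borate | CC1=C([B-](OC(C)C)(OC(C)C)OC(C)C)C(C)(C)CCC1.[Li+] | intermediate (not isolated)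
15 | potassium trifluoro(2,6,6-trimethylcyclohex-1-en-1-yl)borate | CC1=C([B-](F)(F)F)C(C)(C)CCC1.[K+] | intermediate
16 | (2R,3R,5R,6R)-3,6-bis(3-isopropyl-4-methoxyphenyl)-5-(2,6,6-trimethylcyclohex-1-en-1-yl)-1,4-dioxan-2-yl acetate | COc1ccc(cc1C(C)C)[C@H]1O[C@H](OC(C)=O)[C@H](O[C@@H]1C1=C(C)CCCC1(C)C)c1ccc(OC)c(C(C)C)c1 | intermediate (not isolated)
17 | (2R,3R,5R,6R)-2,5-bis(3-isopropyl-4-methoxyphenyl)-3,6-bis(2,6,6-trimethylcyclohex-1-en-1-yl)-1,4-dioxane | COc1ccc(cc1C(C)C)[C@H]1O[C@H](C2=C(C)CCCC2(C)C)[C@H](O[C@@H]1C1=C(C)CCCC1(C)C)c1ccc(OC)c(C(C)C)c1 | intermediate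
18 | monocyclised intermediate: one half is the trans-fused 12-methoxyabietatriene unit (5S,6R,7R,10S), the other half still carries the aryl and 2,6,6-trimethylcyclohexenyl groups | COc1cc2c(cc1C(C)C)[C@H]1O[C@H](C3=C(C)CCCC3(C)C)[C@H](O[C@@H]1[C@H]1C(C)(C)CCC[C@]21C)c1ccc(OC)c(C(C)C)c1 | intermediate (not isolated)
19 | CNP0327150.1, the C2-symmetric dimer of 12-methoxyabieta-8,11,13-triene with oxygen bridges C6–O–C7′ and C6′–O–C7 (5S,6R,7R,10S in each half) | COc1cc2c(cc1C(C)C)[C@H]1O[C@H]3[C@H](O[C@@H]1[C@H]1C(C)(C)CCC[C@]21C)c1cc(C(C)C)c(OC)cc1[C@@]1(C)CCCC(C)(C)[C@H]31 | target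

**Step count**
Total: 9 steps. Longest linear sequence: 7 steps (steps 1 to 5, 8 and 9); steps 6 and 7 form the second branch.

**Steps most likely to fail**

Step 8. The fully substituted boron-bearing carbon of 15 may be too hindered to reach the oxocarbenium carbon, so that protodeboronation of the borate and decay of the ion take over, or the reaction stops after the first addition. The fallback sets out from 9 and makes the same C5–C6 bonds with a less hindered carbon nucleophile by Hosomi–Sakurai allylation. Commercial 3-methylcyclohex-2-en-1-one is treated with Me2CuLi (Et2O, 0 °C) and the enolate is trapped with PhNTf2 to give 3,3-dimethylcyclohex-1-en-1-yl trifluoromethanesulfonate F1. Kumada coupling with Me3SiCH2MgCl (Pd(PPh3)4, Et2O, rt) gives the allylsilane [(3,3-dimethylcyclohex-1-en-1-yl)methyl]trimethylsilane F2. With BF3·OEt2 (CH2Cl2, −78 °C), 9 and F2 should give the bis(2,2-dimethyl-6-methylidenecyclohexyl)dioxane F3: the secondary γ-carbon of the allylsilane (the future C5) attacks each oxocarbenium ion from the face opposite the aryl groups. Under the conditions of step 9 the exocyclic methylene groups of F3 are protonated to the same C10 cations that 17 gives (C5 can adjust through the C5=C10 alkene), so the fallback comes back to the route at 19.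

Step 9. Triflic acid may ionise the para-methoxybenzylic C7–O bonds, with loss of the C7 configuration or cleavage of the dioxane, faster than the arenes capture the C10 cations. The fallback sets out from 17 and separates cation formation from the strong acid. Anhydrous HCl (CH2Cl2, −78 °C) adds across each C5=C10 alkene in the sense that avoids a cation next to the C6 oxygen and gives the bis(tertiary chloride) 2,5-bis(3-isopropyl-4-methoxyphenyl)-3,6-bis(2-chloro-2,6,6-trimethylcyclohexyl)-1,4-dioxane F4. AgSbF6 with 2,6-di-tert-butyl-4-methylpyridine (CH2Cl2, −78 → −20 °C) then abstracts chloride, and the buffered C10 cations alkylate C9. A half with the unproductive C5 configuration can only eliminate back to the alkene and is recycled. The fallback comes back to the route at 19.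

Step 4. In hot acid the para-methoxybenzylic C7–O bond may ionise or the ester may enolise, eroding the (R) configuration, and chain growth to linear oligomers may outrun ring closure. The fallback sets out from 5 and builds linear dimer 6 stepwise without acid or heat, then closes it under activation. One portion of 5 is alkylated on the carboxylate (allyl bromide, KHCO3, DMF) to allyl (2R)-2-hydroxy-2-(3-isopropyl-4-methoxyphenyl)acetate F5. A second portion is bis-silylated (TBSCl, imidazole, DMF) to the silyl ester silyl ether F6, which is not isolated; its silyl ester is cleaved (K2CO3, aqueous MeOH) to the O-TBS acid F7. Steglich esterification (EDC·HCl, DMAP cat., CH2Cl2, 0 °C) joins F7 and F5 to the protected linear dimer F8. Tsuji–Trost deallylation (Pd(PPh3)4, morpholine, THF) gives the O-TBS dimer acid F9, and HF·pyridine (THF, 0 °C) frees the hydroxy group to give seco acid 6, here as an isolated compound. Yamaguchi lactonisation (2,4,6-trichlorobenzoyl chloride, Et3N; then DMAP, toluene, high dilution) closes the six-membered ring, and the fallback comes back to the route at 7.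

**Further compounds**
F1 | step 8 | 3,3-dimethylcyclohex-1-en-1-yl trifluoromethanesulfonate | CC1(C)CCCC(OS(=O)(=O)C(F)(F)F)=C1
F2 | step 8 | [(3,3-dimethylcyclohex-1-en-1-yl)methyl]trimethylsilane | CC1(C)CCCC(C[Si](C)(C)C)=C1
F3 | step 8 | (2R,3R,5R,6R)-2,5-bis(3-isopropyl-4-methoxyphenyl)-3,6-bis(2,2-dimethyl-6-methylidenecyclohexyl)-1,4-dioxane (cyclohexyl C1 configuration not fixed) | COc1ccc(cc1C(C)C)[C@H]1O[C@H](C2C(=C)CCCC2(C)C)[C@H](O[C@@H]1C1C(=C)CCCC1(C)C)c1ccc(OC)c(C(C)C)c1
F4 | step 9 | (2R,3R,5R,6R)-2,5-bis(3-isopropyl-4-methoxyphenyl)-3,6-bis(2-chloro-2,6,6-trimethylcyclohexyl)-1,4-dioxane (cyclohexyl C1 and C2 configuration not fixed) | COc1ccc(cc1C(C)C)[C@H]1O[C@H](C2C(C)(Cl)CCCC2(C)C)[C@H](O[C@@H]1C1C(C)(Cl)CCCC1(C)C)c1ccc(OC)c(C(C)C)c1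
F5 | step 4 | allyl (2R)-2-hydroxy-2-(3-isopropyl-4-methoxyphenyl)acetate | C=CCOC(=O)[C@H](O)c1ccc(OC)c(C(C)C)c1
F6 | step 4 | tert-butyldimethylsilyl (2R)-2-[(tert-butyldimethylsilyl)oxy]-2-(3-isopropyl-4-methoxyphenyl)acetate | CC(C)(C)[Si](C)(C)OC(=O)[C@H](O[Si](C)(C)C(C)(C)C)c1ccc(OC)c(C(C)C)c1
F7 | step 4 | (2R)-2-[(tert-butyldimethylsilyl)oxy]-2-(3-isopropyl-4-methoxyphenyl)acetic acid | OC(=O)[C@H](O[Si](C)(C)C(C)(C)C)c1ccc(OC)c(C(C)C)c1
F8 | step 4 | allyl (2R)-2-{[(2R)-2-[(tert-butyldimethylsilyl)oxy]-2-(3-isopropyl-4-methoxyphenyl)acetyl]oxy}-2-(3-isopropyl-4-methoxyphenyl)acetate | C=CCOC(=O)[C@H](OC(=O)[C@H](O[Si](C)(C)C(C)(C)C)c1ccc(OC)c(C(C)C)c1)c1ccc(OC)c(C(C)C)c1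
F9 | step 4 | (2R)-2-{[(2R)-2-[(tert-butyldimethylsilyl)oxy]-2-(3-isopropyl-4-methoxyphenyl)acetyl]oxy}-2-(3-isopropyl-4-methoxyphenyl)acetic acid | OC(=O)[C@H](OC(=O)[C@H](O[Si](C)(C)C(C)(C)C)c1ccc(OC)c(C(C)C)c1)c1ccc(OC)c(C(C)C)c1
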